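**Strategy.** The cyclohexadienone ring B (C3a–C4–C5–C6–C7–C7a) is cut at C4–C3a and C7–C7a. This exposes ring A as a latent γ-butyrolactone: C7a (bearing O1 and the C7=C7a enol ether) is its acyl carbon and C3a its α-carbon. The lactone, as its ketene acetal, is a two-carbon nucleophile/electrophile. An open-chain C4–C7 unit carrying the preformed quaternary C5 stereocentre, a C4 acetal and a C7 silyl enol ether is the matching four-carbon electrophile/nucleophile. One Lewis-acid cascade forms both C–C bonds; base-induced loss of two methanols then erases the four transient stereocentres, so all diastereomers converge on the dienone.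

Key step: step 9

Remarks on the chemistry:
- Atom labels follow the benzofuran numbering of the target (O1, C2, C3, C3a, C4–C7, C7a); ring A is the dihydrofuran, ring B the carbocycle. The target is (2S,3S,5R), with 2-aryl/3-methyl trans.
- Assumption: methyl 3,3-dimethoxy-2-oxopropanoate (7) is taken as a purchasable α-keto ester.
- The target is a 6-allyl-6-methoxycyclohexa-2,4-dienone and is expected to be prone to allyl migration under acid or heat, so the dienone is unveiled last, under base, at or below 0 °C.

**Step 1**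
Reactants: 1 3,4,5-trimethoxybenzaldehyde
Product: 2 (1S,2S)-2-methyl-1-(3,4,5-trimethoxyphenyl)but-3-en-1-ol
Conditions: (E)-crotyl-B(pin) (1.2 equiv), (S)-TRIP phosphoric acid (5 mol %), toluene, −30 °C; aqueous work-up
Reagents that add atoms: (E)-crotylboronic acid pinacol ester, C/C=C/CB1OC(C)(C)C(C)(C)O1
Why: Chiral-phosphoric-acid-catalysed crotylboration through a closed chair (Zimmerman–Traxler) transition state, in which the E-boronate gives the anti C1/C2 relationship and the (S)-catalyst, the antipode expected to direct si-face attack, sets 1S,2S.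

**Step 2**
Reactants: 2 (1S,2S)-2-methyl-1-(3,4,5-trimethoxyphenyl)but-3-en-1-ol
Product: 3 (1S,2S)-2-methyl-1-(3,4,5-trimethoxyphenyl)butane-1,4-diol
Conditions: 9-BBN (2.5 equiv), THF, 0 °C → rt; then NaOH, H2O2, 0 °C
Reagents that add atoms: hydrogen peroxide, OO
Why: Anti-Markovnikov Brown hydroboration–oxidation of the terminal alkene, which leaves both stereocentres untouched.

**Step 3**
Reactants: 3 (1S,2S)-2-methyl-1-(3,4,5-trimethoxyphenyl)butane-1,4-diol
Product: 4 (4S,5S)-4-methyl-5-(3,4,5-trimethoxyphenyl)oxolan-2-one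
Conditions: TEMPO (10 mol %), PhI(OAc)2 (2.5 equiv), CH2Cl2, rt
Reagents that add atoms: none
Why: Oxidative lactonisation, in which the primary alcohol is oxidised selectively, the aldehyde closes to the lactol and this is oxidised on to the trans lactone.

**Step 4**
Reactants: 4 (4S,5S)-4-methyl-5-(3,4,5-trimethoxyphenyl)oxolan-2-one
Product: 6 (4S,5S)-2,2-dimethoxy-4-methyl-5-(3,4,5-trimethoxyphenyl)oxolane, via lactonium tetrafluoroborate 5 (not isolated)
Conditions: Me3O·BF4, CH2Cl2, rt; then NaOMe, MeOH, −78 → 0 °C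
Reagents that add atoms: trimethyloxonium tetrafluoroborate, C[O+](C)C.F[B-](F)(F)F; sodium methoxide, [Na+].[O-]C
Why: O-Methylation of the lactone carbonyl with Meerwein's salt gives the dialkoxycarbenium ion, which methoxide captures at C2 to give the cyclic ortho ester without touching C4 or C5.

**Step 5**
Reactants: 7 methyl 3,3-dimethoxy-2-oxopropanoate
Product: 8 methyl (2R)-2-(dimethoxymethyl)-2-hydroxypent-4-enoate
Conditions: tetraallyltin, In(OTf)3 (10 mol %), C2-symmetric N,N′-dioxide ligand from (S)-pipecolic acid and 2,6-diisopropylaniline (10 mol %), DMF, 0 °C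
Reagents that add atoms: tetraallyltin, C=CC[Sn](CC=C)(CC=C)CC=C
Why: Catalytic enantioselective Keck-type allylstannane addition to an α-keto ester, in which two-point binding of the 1,2-dicarbonyl to the chiral In(OTf)3 complex exposes one ketone face and the ligand antipode is chosen to give 2R.

**Step 6**
Reactants: 8 methyl (2R)-2-(dimethoxymethyl)-2-hydroxypent-4-enoate
Product: 9 methyl (2R)-2-(dimethoxymethyl)-2-methoxypent-4-enoate
Conditions: NaH, MeI, THF/DMF, 0 °C
Reagents that add atoms: iodomethane, CI
Why: Williamson etherification of the tertiary alkoxide, with no enolisable position that could endanger the quaternary centre.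

**Step 7**
Reactants: 9 methyl (2R)-2-(dimethoxymethyl)-2-methoxypent-4-enoate
Product: 11 (3R)-3-(dimethoxymethyl)-1,3-dimethoxyhex-5-en-2-one, via Weinreb amide 10 (not isolated)
Conditions: MeNHOMe·HCl, iPrMgCl, THF, −20 → 0 °C; then MeOCH2Li (from Bu3SnCH2OMe, n-BuLi, THF, −78 °C), −78 °C; NH4Cl work-up
Reagents that add atoms: tributyl(methoxymethyl)stannane, CCCC[Sn](CCCC)(CCCC)COC; N,O-dimethylhydroxylamine hydrochloride (atoms in 10 only), CNOC.Cl
Why: One-pot Weinreb ketone synthesis, in which the magnesium amide converts the ester into the N-methoxy-N-methylamide and its chelated tetrahedral adduct with MeOCH2Li (from tin–lithium exchange) stops at the ketone.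

**Step 8**
Reactants: 11 (3R)-3-(dimethoxymethyl)-1,3-dimethoxyhex-5-en-2-one
Product: 12 {[(1Z,3S)-3-(dimethoxymethyl)-1,3-dimethoxyhexa-1,5-dien-2-yl]oxy}trimethylsilane
Conditions: LiN(SiMe3)2, TMSCl, THF, −78 °C; Et3N, pentane work-up
Reagents that add atoms: chlorotrimethylsilane, C[Si](C)(C)Cl
Why: Kinetic enolisation with in-situ silylation gives a single regioisomer because the quaternary C3 leaves C1 as the only enolisable position (the S descriptor reflects only a change in CIP priorities).

**Step 9**
Reactants: 6 (4S,5S)-2,2-dimethoxy-4-methyl-5-(3,4,5-trimethoxyphenyl)oxolane; 12 {[(1Z,3S)-3-(dimethoxymethyl)-1,3-dimethoxyhexa-1,5-dien-2-yl]oxy}trimethylsilane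
Product: 15 (2S,3S,5R)-5,7-dimethoxy-3-methyl-5-(prop-2-en-1-yl)-2-(3,4,5-trimethoxyphenyl)-2,3-dihydro-1-benzofuran-6(5H)-one, via ketene acetal 13 (not isolated), via bicyclic ketal 14 (not isolated)
Conditions: 6 (1.3 equiv), TMSOTf (1.4 equiv), iPr2NEt (1.6 equiv), CH2Cl2, 0 °C; then 12, TMSOTf (0.5 equiv), −78 → −40 °C; then KOtBu (excess), THF, −40 → 0 °C
Reagents that add atoms: none
Why: Proposed new method: after TMSOTf/iPr2NEt has turned ortho ester 6 into ketene acetal 13, TMSOTf ionises the neopentyl dimethyl acetal of 12 to a C4 oxocarbenium ion, which 13 captures at C3a (bond C4–C3a); the resulting 2-methoxyoxolan-2-ylium ion at C7a is then trapped intramolecularly by the C7 silyl enol ether (bond C7–C7a) with release of TMSOMe, so the acid is regenerated. The closest known reaction types are the Mukaiyama additions of silyl enol ethers and ketene acetals to acetals and ortho esters and the Lewis-acid formal [4+2] cycloaddition of 3-alkoxycyclobutanone-derived 1,4-zwitterions with enol ethers; an open-chain acetal/enol silane as the 1,4-dipole with a lactone-derived ketene acetal as the two-carbon partner has not been shown. Ring B closes in a 6-(enolendo)-exo-trig mode, ring A being carried intact. No permanent stereocentre is created: C3a, C4, C7 and C7a of 14 form as mixtures and are all erased when KOtBu removes two molecules of methanol (E1cB across C7/C7a, then vinylogous E1cB across C3a/C4), so every diastereomer of 14 should converge on 15, whose C5 (from 12) and C2/C3 (from 6) are not touched. The step needs a single regiochemistry and capture of the oxocarbenium ion by 13 before the enol silane reacts; the quaternary C5 secures the first (only C7 can be the enol carbon, only C4 the acetal carbon) and the much higher nucleophilicity of the ketene acetal the second. The dienone is exposed only to base at or below 0 °C, because acid or heat would be expected to trigger allyl migration.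

**Compound list**
1 | 3,4,5-trimethoxybenzaldehyde | COc1cc(C=O)cc(OC)c1OC | starting material
2 | (1S,2S)-2-methyl-1-(3,4,5-trimethoxyphenyl)but-3-en-1-ol | C=C[C@H](C)[C@H](O)c1cc(OC)c(OC)c(OC)c1 | intermediate
3 | (1S,2S)-2-methyl-1-(3,4,5-trimethoxyphenyl)butane-1,4-diol | OCC[C@H](C)[C@H](O)c1cc(OC)c(OC)c(OC)c1 | intermediate
4 | (4S,5S)-4-methyl-5-(3,4,5-trimethoxyphenyl)oxolan-2-one | O=C1C[C@H](C)[C@@H](c2cc(OC)c(OC)c(OC)c2)O1 | intermediate
5 | (4S,5S)-2-methoxy-4-methyl-5-(3,4,5-trimethoxyphenyl)-4,5-dihydro-3H-furan-1-ium tetrafluoroborate (O-methyl lactonium salt) | C[O+]=C1C[C@H](C)[C@@H](c2cc(OC)c(OC)c(OC)c2)O1.F[B-](F)(F)F | intermediate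
6 | (4S,5S)-2,2-dimethoxy-4-methyl-5-(3,4,5-trimethoxyphenyl)oxolane | COC1(OC)C[C@H](C)[C@@H](c2cc(OC)c(OC)c(OC)c2)O1 | intermediate
7 | methyl 3,3-dimethoxy-2-oxopropanoate | COC(OC)C(=O)C(=O)OC | starting material
8 | methyl (2R)-2-(dimethoxymethyl)-2-hydroxypent-4-enoate | C=CC[C@](O)(C(=O)OC)C(OC)OC | intermediate
9 | methyl (2R)-2-(dimethoxymethyl)-2-methoxypent-4-enoate | C=CC[C@](OC)(C(=O)OC)C(OC)OC | intermediate
10 | (2R)-2-(dimethoxymethyl)-N,2-dimethoxy-N-methylpent-4-enamide | C=CC[C@](OC)(C(=O)N(C)OC)C(OC)OC | intermediate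
11 | (3R)-3-(dimethoxymethyl)-1,3-dimethoxyhex-5-en-2-one | C=CC[C@](OC)(C(=O)COC)C(OC)OC | intermediate
12 | {[(1Z,3S)-3-(dimethoxymethyl)-1,3-dimethoxyhexa-1,5-dien-2-yl]oxy}trimethylsilane | C=CC[C@](OC)(/C(O[Si](C)(C)C)=C/OC)C(OC)OC | intermediate
13 | (2S,3S)-5-methoxy-3-methyl-2-(3,4,5-trimethoxyphenyl)-2,3-dihydrofuran | COC1=C[C@H](C)[C@@H](c2cc(OC)c(OC)c(OC)c2)O1 | intermediate
14 | (2S,3S,5R)-4,5,7,7a-tetramethoxy-3-methyl-5-(prop-2-en-1-yl)-2-(3,4,5-trimethoxyphenyl)-3,3a,4,5,7,7a-hexahydro-1-benzofuran-6(2H)-one (mixture at C3a, C4, C7, C7a) | C=CC[C@@]1(OC)C(OC)C2C(OC)(C(OC)C1=O)O[C@H](c1cc(OC)c(OC)c(OC)c1)[C@H]2C | intermediate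
15 | (2S,3S,5R)-5,7-dimethoxy-3-methyl-5-(prop-2-en-1-yl)-2-(3,4,5-trimethoxyphenyl)-2,3-dihydro-1-benzofuran-6(5H)-one | C=CC[C@@]1(OC)C=C2C(=C(OC)C1=O)O[C@H](c1cc(OC)c(OC)c(OC)c1)[C@H]2C | target

**Total step count:** 9. **Longest linear sequence:** 5 steps (1–4 then 9, or 5–8 then 9).

**Steps most likely to fail**

1. Step 9 (proposed new method). The cascade may stop after the first C–C bond if the oxolanylium ion loses its O-methyl group or is quenched before the enol silane closes. The ketene acetal may be protonated and self-condense. The benzylic C2–O1 bond may ionise under TMSOTf, and the dienone may undergo allyl migration if acid survives into the warm-up. The fallback uses known steps only and sets out from lactone 4 and ketone 11. Lactone 4 is converted with LDA/TMSCl into the silyl ketene acetal F1. F1 adds to the dimethyl acetal of 11 under catalytic TMSOTf (Mukaiyama addition to an acetal, CH2Cl2, −78 °C) to give the lactone F2 (C4–C3a bond). LiN(SiMe3)2 in THF then forms the enolate of the methoxymethyl ketone, which attacks the lactone carbonyl (Dieckmann-type Claisen condensation, C7–C7a bond) to give the ring-opened hydroxy 1,3-diketone F3. PPTS/MgSO4 closes the vinylogous ester F4 by cyclodehydration, and KOtBu in THF at 0 °C eliminates methanol, which comes back to the route at 15.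

2. Step 5. Facial discrimination may be poor because both the ester and the acetal can chelate the metal, and allyl transfer to the Lewis-acid-activated acetal may compete. The fallback replaces asymmetric catalysis by resolution and sets out from 7. Barbier allylation with allyl bromide and indium metal in THF/H2O gives the racemic hydroxy ester F5, and LiOH saponification gives the racemic acid F6. Fractional crystallisation with 1-phenylethylamine (whichever enantiomer makes the required salt the less soluble one) gives the ammonium salt F7 of the R acid. MeI/K2CO3 in DMF re-esterifies it and comes back to the route at 8.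

3. Step 4. During the slow O-methylation the benzylic C5–O bond of lactonium ion 5 may ionise reversibly, leading to epimerisation or elimination to a styrene, and the ortho ester may be lost to adventitious acid on isolation. The fallback avoids cationic activation of the lactone and sets out from 4. Lawesson's reagent (toluene, 90 °C) gives the thionolactone F8. LDA then MeI S-methylates the enethiolate to the ketene O,S-acetal F9. F9 takes the place of 13 in the cascade of step 9 with 12 (catalytic TMSOTf, −78 °C) and gives the O,S-ketal F10, from which KOtBu removes methanethiol and methanol; this comes back to the route at 15.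

Further compounds
F1 | step 9 | trimethyl{[(2S,3S)-3-methyl-2-(3,4,5-trimethoxyphenyl)-2,3-dihydrofuran-5-yl]oxy}silane | C[Si](C)(C)OC1=C[C@H](C)[C@@H](c2cc(OC)c(OC)c(OC)c2)O1
F2 | step 9 | (4S,5S)-4-methyl-3-[(2R)-1,2,4-trimethoxy-3-oxo-2-(prop-2-en-1-yl)butyl]-5-(3,4,5-trimethoxyphenyl)oxolan-2-one (mixture at C3 and C1′) | C=CC[C@](OC)(C(=O)COC)C(OC)C1C(=O)O[C@H](c2cc(OC)c(OC)c(OC)c2)[C@H]1C
F3 | step 9 | (4R)-6-[(1S,2S)-1-hydroxy-1-(3,4,5-trimethoxyphenyl)propan-2-yl]-2,4,5-trimethoxy-4-(prop-2-en-1-yl)cyclohexane-1,3-dione (mixture at C2, C5, C6) | C=CC[C@@]1(OC)C(OC)C([C@H](C)[C@H](O)c2cc(OC)c(OC)c(OC)c2)C(=O)C(OC)C1=O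
F4 | step 9 | (2S,3S,5R)-4,5,7-trimethoxy-3-methyl-5-(prop-2-en-1-yl)-2-(3,4,5-trimethoxyphenyl)-3,3a,4,5-tetrahydro-1-benzofuran-6(2H)-one (mixture at C3a, C4) | C=CC[C@@]1(OC)C(OC)C2C(=C(OC)C1=O)O[C@H](c1cc(OC)c(OC)c(OC)c1)[C@H]2C
F5 | step 5 | methyl 2-(dimethoxymethyl)-2-hydroxypent-4-enoate (racemic) | C=CCC(O)(C(=O)OC)C(OC)OC
F6 | step 5 | 2-(dimethoxymethyl)-2-hydroxypent-4-enoic acid (racemic) | C=CCC(O)(C(=O)O)C(OC)OC
F7 | step 5 | 1-phenylethylammonium (2R)-2-(dimethoxymethyl)-2-hydroxypent-4-enoate (one enantiomer of the amine, its stereocentre left unspecified in the SMILES) | C=CC[C@](O)(C(=O)[O-])C(OC)OC.CC([NH3+])c1ccccc1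
F8 | step 4 | (4S,5S)-4-methyl-5-(3,4,5-trimethoxyphenyl)oxolane-2-thione | S=C1C[C@H](C)[C@@H](c2cc(OC)c(OC)c(OC)c2)O1
F9 | step 4 | (2S,3S)-3-methyl-5-(methylsulfanyl)-2-(3,4,5-trimethoxyphenyl)-2,3-dihydrofuran | CSC1=C[C@H](C)[C@@H](c2cc(OC)c(OC)c(OC)c2)O1
F10 | step 4 | (2S,3S,5R)-4,5,7-trimethoxy-3-methyl-7a-(methylsulfanyl)-5-(prop-2-en-1-yl)-2-(3,4,5-trimethoxyphenyl)-3,3a,4,5,7,7a-hexahydro-1-benzofuran-6(2H)-one (mixture at C3a, C4, C7, C7a) | C=CC[C@@]1(OC)C(OC)C2C(SC)(C(OC)C1=O)O[C@H](c1cc(OC)c(OC)c(OC)c1)[C@H]2C
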